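The data stem from a simulated flask for substances that don't exist.

Fraction of the charge per hour is the unit to reckon in, since you are asked what stands in a flask after a stated time. Eta and zeta carry more third substrate than the earlier runs and differ from each other in time.

| setting | birch | larch | eta | zeta |
|---|---|---|---|---|
| starting material | 10 mM | 10 mM | 10 mM | 10 mM |
| second substrate | 0.50 equiv | 0.50 equiv | 0.500 equiv | 0.500 equiv |
| third substrate | 0.25 equiv | 0.38 equiv | 0.500 equiv | 0.500 equiv |
| solid reagent | 1.2 equiv | 1.2 equiv | 1.20 equiv | 1.20 equiv |
| protic impurity | 1 mM | 1 mM | 1.00 mM | 1.00 mM |
| remark | run made earlier | run made earlier |  |  |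
| time |  |  | 3.0 h | 4.0 h |

| run | time / h | over-reaction product / % | starting material / % | target / % |
|---|---|---|---|---|
| birch | 0.250 | 1 | 100 | 4 |
| birch | 0.417 | 1 | 96 | 3 |
| birch | 0.833 | 2 | 90 | 4 |
| birch | 1.50 | 9 | 85 | 5 |
| birch | 3.00 | 26 | 69 | 7 |
| larch | 0.250 | 1 | 95 | 0 |
| larch | 0.417 | 0 | 97 | 1 |
| larch | 0.833 | 3 | 92 | 2 |
| larch | 1.50 | 9 | 86 | 9 |
| larch | 3.00 | 24 | 66 | 4 |

(scatter of a reading: 2 percentage points)

- solid, in amounts per volume of the solution: solid reagent
- reactions considered so far: starting material + partner -> target; second substrate + partner -> second product; third substrate + partner -> third product; solid reagent <-> partner; partner + protic impurity -> quenched reagent; target -> over-reaction product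
- at the start none of the solid reagent is in solution

- which of these there is most of at the end, counted by the starting material in it, eta (over-reaction product / target / starting material)
- which of these there is most of at the end, counted by the starting material in it, zeta (over-reaction product / target / starting material)
- how much there is at the end of the one of these that leads, in percent of the starting material charged: eta
- how much there is at the end of the one of these that leads, in percent of the starting material charged: zeta

At 3.00 h, birch shows 69% starting material and larch 66%, a mean of 67.5%. The shift between them is about the scatter of 2 percentage points, so I take the third substrate as a small effect and put eta near that mean. That gives 0.108 h⁻¹ as the drain, the fraction of the charged starting material lost per hour, averaged from the start.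

Now take two extremes for zeta. If partner arrives at a fixed rate and starting material takes a fixed share, the drain stays constant and 56.7% remains. If partner instead stands at a fixed level, the loss is first order and 59.2% remains. I put zeta between these, and nearer the line: the birch readings fall by 15 points over the first 1.50 h and by 16 points over the next stretch of equal length, which shows no slowing within the scatter. I expect starting material to lead zeta, since on the line 56.7% exceeds 43.3%, the whole loss, which over-reaction product and target must share.

The forecast, to which the nearly linear fall suggests that “supply of partner from the solid limits the rate”, names starting material for eta at 69% (62% to 76%) and starting material for zeta at 56% (46% to 65%), close to my line.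

The flasks give starting material at 68.3% in eta and starting material at 57.1% in zeta.

    starting material + partner → target (k = 270 M⁻¹ h⁻¹)
    second substrate + partner → second product (k = 430 M⁻¹ h⁻¹)
    third substrate + partner → third product (k = 28.0 M⁻¹ h⁻¹)
    solid reagent ⇌ partner, rate k4*(cs4 - [partner]) while solid is left; crystals form when [partner] > cs4 (solubility = 5.20 mM, k = 0.450 h⁻¹)
    partner + protic impurity → quenched reagent (k = 100 M⁻¹ h⁻¹)
    target → over-reaction product (k = 1.40 h⁻¹)

Eta's drain came to 0.106 h⁻¹ and zeta's to 0.107 h⁻¹, matching the carried value, but neither flask is at rest. Eta still holds 46.8% of its solid reagent and 7.87% target. Ten times the time takes its starting material to 31.3%, a further fall that the carried drain, if it held, covers in 3.43 h. Read at 12 h, eta already stands at 31.3%, with its solid reagent, the limiting reagent, at 0%. Zeta at ten times its time also holds 31.3% starting material, and over-reaction product leads at 68.7%.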